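**Plan**
- Retrosynthesis: cut the trisubstituted C=C of the side chain (aldol condensation of a ring-B CH2CHO arm with dienal 3), then the bond from the ring-B CH to that arm (anti opening of a cyclopentene epoxide), then in one stroke the two bonds that tie the CH2–CH2 unit of ring B to the spiro carbon and to the arm-bearing carbon ((3+2)); ring A (the cyclohexane) goes back to (S)-carvone.
- Enabling feature: in ring B (the cyclopentane) the spiro carbon, the carbinol carbon and the arm-bearing CH are a three-carbon unit with oxygen on its middle carbon, i.e. a 2-alkoxyallyl (oxyallyl) cation that takes up a two-carbon enol ether at its two ends; the ring-A carbon that ends as the alkylidene carbon of the enal is 1,3 to the spiro carbon and can hold that enol ether on an axial oxygen over one face.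
- Forward: carvone is dressed to ring A (steps 3–8); the tethered (3+2) builds ring B on the former ketone carbon and sheds the tether as a spiro-cyclopentenone (step 9); the enone is transposed to an alkene, epoxidised and opened (steps 10, 16–18); the ring-A enal unit is made and masked (steps 11–15, unmasked in 22–23); the side chain is joined last (steps 19–21).
- Stereochemistry: carvone's stereocentre steers the enone epoxidation (tertiary carbinol) and the α′-alkylation (CH with the hydroxypropyl chain) and, after Criegee oxidation with retention, holds the tether that fixes the spiro centre; the carbinol/arm pair comes from hydroxyl-directed epoxidation and anti opening; the alkene geometries come from Heck coupling, aldol condensation and equilibration of the ring-A enal.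

Key step: step 9

Assumption: the ring-A enal should equilibrate (iodine) to the isomer with CHO syn to the ring CH that bears the hydroxypropyl chain (the target geometry), because formyl causes less allylic 1,3-strain there than methyl.

Step 1
Reactants: 1 6-methylhept-5-en-2-one
Product: 2 6-methylhepta-1,5-dien-2-yl trifluoromethanesulfonate
Conditions: LiN(i-Pr)2, THF, −78 °C; then PhNTf2, −78 to 0 °C
Reagents that add atoms: N-phenylbis(trifluoromethanesulfonimide), O=S(=O)(N(c1ccccc1)S(=O)(=O)C(F)(F)F)C(F)(F)F
Why: Kinetic deprotonation of the methyl ketone at its methyl group and O-sulfonylation of the less substituted enolate should give the terminal enol triflate (enolate triflation).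

Step 2
Reactants: 2 6-methylhepta-1,5-dien-2-yl trifluoromethanesulfonate
Product: 3 (2E)-8-methyl-4-methylidenenona-2,7-dienal
Conditions: acrolein, Pd(OAc)2 (5 mol %), PPh3 (10 mol %), Et3N, DMF, 60 °C
Reagents that add atoms: acrolein, C=CC=O
Why: Mizoroki–Heck coupling of the enol triflate with acrolein should give the (E)-dienal, since syn insertion and syn β-hydride elimination place formyl trans to the new C–C bond.

Step 3
Reactants: 4 (S)-(+)-carvone; 5 tert-butyl(3-iodopropoxy)dimethylsilane
Product: 6 6-[3-(tert-butyldimethylsilyloxy)propyl]carvone (chain trans to isopropenyl)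
Conditions: LiN(i-Pr)2, THF, −78 °C; then 5, DMPU, −78 to −10 °C
Reagents that add atoms: none
Why: Kinetic α′-deprotonation of carvone and enolate alkylation anti to the neighbouring isopropenyl group should set the chain-bearing carbon trans to isopropenyl, which is also the more stable diequatorial epimer.

Step 4
Reactants: 6 6-[3-(tert-butyldimethylsilyloxy)propyl]carvone
Product: 7 epoxy ketone (epoxide oxygen trans to isopropenyl)
Conditions: 30% aq. H2O2, NaOH (cat.), MeOH, 0 °C
Reagents that add atoms: hydrogen peroxide, OO
Why: Weitz–Scheffer epoxidation, in which hydroperoxide adds to the enone β-carbon from the face opposite the isopropenyl group, so that the oxygen of the later tertiary carbinol ends trans to isopropenyl and cis to the chain.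

Step 5
Reactants: 7 epoxy ketone
Product: 9 acetoxy epoxy ketone (acetoxy on the face that held isopropenyl), via methoxy hydroperoxide 8 (not isolated)
Conditions: O3, CH2Cl2/MeOH, −78 °C; then Ac2O, Et3N, DMAP (cat.), 0 to 40 °C
Reagents that add atoms: ozone, O=[O+][O-]; methanol, CO
Why: Ozonolysis in methanol gives the α-methoxy hydroperoxide, whose peracetate undergoes Criegee rearrangement with migration of the ring carbon and retention of configuration, so isopropenyl becomes acetoxy on the same face.

Step 6
Reactants: 9 acetoxy epoxy ketone
Product: 10 tertiary 1-ethoxyvinyl carbinol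
Conditions: CH2=C(OEt)Li (from ethyl vinyl ether and t-BuLi, THF, −78 to 0 °C), CeCl3, THF, −78 °C
Reagents that add atoms: ethyl vinyl ether, C=COCC
Why: Organocerium 1,2-addition of an acyl-anion equivalent to the hindered, enolizable ketone without deprotonation or attack on acetate and epoxide; the configuration of the new carbinol carbon does not matter because this carbon is ionized in step 9.

Step 7
Reactants: 10 tertiary 1-ethoxyvinyl carbinol
Product: 11 triol (two tertiary hydroxyls and one secondary hydroxyl)
Conditions: LiEt3BH (excess), THF, 0 to 23 °C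
Reagents that add atoms: none
Why: Hydride reduction in which LiEt3BH opens the trisubstituted epoxide by SN2 attack at its secondary carbon, leaving the tertiary C–O bond and its configuration intact, and also cleaves the acetate to the secondary alcohol.

Step 8
Reactants: 11 triol
Product: 12 vinyl ether of the secondary hydroxyl
Conditions: vinyl acetate, [Ir(cod)Cl]2 (2 mol %), Na2CO3, toluene, 100 °C
Reagents that add atoms: vinyl acetate, C=COC(C)=O
Why: Iridium-catalysed transfer vinylation should etherify only the secondary hydroxyl, the two tertiary ones being too hindered, under basic conditions that spare the acid-labile enol ether.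

Step 9
Reactants: 12 vinyl ether of the secondary hydroxyl
Product: 15 spiro enone diol (6,9-dihydroxy-6-methyl-10-(silyloxypropyl)spiro[4.5]dec-2-en-1-one), via bis-silyl ether 13 (not isolated), via oxa-bridged cycloadduct 14 (not isolated)
Conditions: Me3SiOTf (3 equiv), 2,6-di-tert-butyl-4-methylpyridine, CH2Cl2 (0.005 M), −78 to 0 °C; then 0.1 M aq. HCl, THF, 0 °C
Reagents that add atoms: water, O
Why: Proposed new method: Me3SiOTf silylates both tertiary hydroxyls and ionizes the allylic tertiary silyl ether to a 2-ethoxyallyl cation whose ends are the ring-A carbon (the future spiro carbon) and the exocyclic CH2. The vinyl ether held on the axial ring-A oxygen two carbons away attacks the ring terminus through a chair-like six-membered transition state (6-endo-trig for the vinyl ether; first new bond), and the cyclic oxocarbenium ion so formed is captured by the terminal carbon of the remaining ethyl enol ether (5-(enolendo)-exo-trig; second new bond, closing the cyclopentane), so the net event is an intramolecular (3+2) cycloaddition of an oxyallyl cation equivalent with an enol ether. The closest known reaction types are the Lewis-acid-mediated (3+2) cyclopentannulation of 2-siloxyallyl or 2-alkoxyallyl cations with enol ethers and vinyl sulfides, and cation–olefin cyclization ended by an enol ether. The only new stereocentre that survives, the spiro carbon, is set by the tether, because the two-carbon unit can reach only the face of the cation on which the ring oxygen sits, the face anti to the side chain and to the tertiary silyloxy group. The step needs attack at the tertiary rather than the primary terminus and C- rather than O-closure: the short tether (six- against eight-membered ring) secures the first and the O-ethyl enol ether, which can react only through carbon, the second. The strained oxa-bridged adduct should then lose the bridging alkoxide by Lewis-acid-assisted β-elimination through its enol ether, and aqueous acid hydrolyses the resulting ethoxy-substituted cation and the silyl ethers, which returns the tether oxygen as the free secondary hydroxyl.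

Step 10
Reactants: 15 spiro enone diol
Product: 17 spiro[4.5]dec-1-ene-6,9-diol, via tosylhydrazone 16 (not isolated)
Conditions: TsNHNH2, EtOH, 60 °C; then catecholborane, CHCl3, 0 °C; then NaOAc·3H2O, 65 °C
Reagents that add atoms: none
Why: Reductive 1,3-transposition of an enone: catecholborane reduces the C=N bond of the tosylhydrazone, and loss of sulfinate and then of N2 by a retro-ene shift delivers hydrogen to the former β-carbon and moves the double bond to the former carbonyl carbon.

Step 11
Reactants: 17 spiro[4.5]dec-1-ene-6,9-diol
Product: 18 9-ketone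
Conditions: 1,1,1-triacetoxy-1,1-dihydro-1,2-benziodoxol-3(1H)-one, NaHCO3, CH2Cl2, 23 °C
Reagents that add atoms: none
Why: Periodinane oxidation converts the only secondary alcohol into the ketone, and the tertiary alcohol cannot react.

Step 12
Reactants: 18 9-ketone
Product: 19 9-isopropenyl carbinol
Conditions: CH2=C(CH3)MgBr, CeCl3, THF, −78 °C
Reagents that add atoms: isopropenylmagnesium bromide, C=C(C)[Mg]Br
Why: Organocerium 1,2-addition to the hindered α-branched ketone without enolization; either carbinol epimer serves because this stereocentre is removed in step 13.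

Step 13
Reactants: 19 9-isopropenyl carbinol
Product: 20 ring-A enal (CHO syn to the ring CH that bears the chain)
Conditions: pyridinium chlorochromate (C5H5NH)[CrO3Cl], NaOAc, 4 Å molecular sieves, CH2Cl2, 23 °C; then I2 (5 mol %), CH2Cl2, ambient light
Reagents that add atoms: pyridinium chlorochromate, [O-][Cr](=O)(=O)Cl.c1cc[nH+]cc1
Why: Babler–Dauben oxidative transposition, in which the tertiary allylic chromate ester undergoes a [3,3] shift and the primary chromate is oxidized to the tetrasubstituted enal; iodine-catalysed equilibration should favour the isomer with formyl syn to the more substituted ring carbon.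

Step 14
Reactants: 20 ring-A enal
Product: 21 ring-A allylic alcohol
Conditions: NaBH4, CeCl3·7H2O, MeOH, −40 °C
Reagents that add atoms: none
Why: Luche reduction adds hydride 1,2 to the enal and leaves the alkene geometry untouched.

Step 15
Reactants: 21 ring-A allylic alcohol
Product: 22 bis(tert-butyldimethylsilyl) ether
Conditions: t-BuMe2SiCl, imidazole, DMF, 23 °C
Reagents that add atoms: tert-butyldimethylsilyl chloride, CC(C)(C)[Si](C)(C)Cl
Why: Silylation of the primary allylic alcohol (the tertiary alcohol is inert) masks the future enal against the nucleophiles and hydrides of steps 17 to 20.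

Step 16
Reactants: 22 bis(tert-butyldimethylsilyl) ether
Product: 23 ring-B epoxide (oxygen on the face of the tertiary hydroxyl)
Conditions: VO(acac)2 (5 mol %), t-BuOOH, CH2Cl2, 0 to 23 °C
Reagents that add atoms: tert-butyl hydroperoxide, CC(C)(C)OO
Why: Hydroxyl-directed epoxidation, in which the vanadate ester of the homoallylic tertiary hydroxyl delivers oxygen to the cyclopentene face on which that hydroxyl lies, while the undirected tetrasubstituted alkene is left alone.

Step 17
Reactants: 23 ring-B epoxide
Product: 24 hydroxy nitrile (cyanomethyl trans to the new hydroxyl)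
Conditions: LiCH2CN (from CH3CN and n-BuLi, THF, −78 °C); then 23, −78 to 50 °C
Reagents that add atoms: acetonitrile, CC#N
Why: SN2 epoxide opening by lithioacetonitrile at the carbon remote from the spiro centre (the neopentyl carbon is blocked) and anti to the epoxide oxygen, which sets the trans carbinol/arm pair and its configuration relative to the spiro centre.

Step 18
Reactants: 24 hydroxy nitrile
Product: 25 hydroxy aldehyde
Conditions: i-Bu2AlH, CH2Cl2, −78 °C; then aq. KNaC4H4O6
Reagents that add atoms: water, O
Why: Partial reduction of the nitrile to the aluminium imine, which hydrolyses to the aldehyde on work-up.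

Step 19
Reactants: 25 hydroxy aldehyde; 3 (2E)-8-methyl-4-methylidenenona-2,7-dienal
Product: 26 2-substituted (2E,4E)-trienal
Conditions: pyrrolidine (20 mol %), benzoic acid (20 mol %), CH2Cl2, 23 °C
Reagents that add atoms: none
Why: Amine-catalysed cross-aldol condensation, in which the enamine of enolizable 25 adds to the iminium ion of dienal 3 and elimination gives the thermodynamically preferred (E)-2-substituted enal, with the dienyl chain trans to formyl and thus cis to ring B as in the target.

Step 20
Reactants: 26 2-substituted (2E,4E)-trienal
Product: 27 primary allylic alcohol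
Conditions: NaBH4, CeCl3·7H2O, MeOH/THF, −40 °C
Reagents that add atoms: none
Why: Luche 1,2-reduction of the only aldehyde present (the ring-A enal is still masked) gives the primary allylic alcohol.

Step 21
Reactants: 27 primary allylic alcohol
Product: 28 allylic acetate
Conditions: Ac2O (1.1 equiv), pyridine, CH2Cl2, 0 °C
Reagents that add atoms: acetic anhydride, CC(=O)OC(C)=O
Why: Selective acylation of the unhindered primary allylic alcohol over the secondary hydroxyl next to the spiro carbon and over the tertiary hydroxyl.

Step 22
Reactants: 28 allylic acetate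
Product: 29 desilylated triol acetate
Conditions: HF·pyridine, pyridine, THF, 0 to 23 °C
Reagents that add atoms: none
Why: Buffered fluoride desilylation cleaves both primary silyl ethers without touching the allylic acetate or the polyene.

Step 23
Reactants: 29 desilylated triol acetate
Product: 30 CNP0204268.2 (target)
Conditions: MnO2 (activated, excess), CH2Cl2, 23 °C
Reagents that add atoms: none
Why: Chemoselective allylic oxidation, since MnO2 oxidizes only the allylic primary alcohol, with retention of alkene geometry, and leaves the saturated primary and secondary alcohols alone.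

**Compound list**
1 | 6-methylhept-5-en-2-one | CC(=O)CCC=C(C)C | starting material
2 | 6-methylhepta-1,5-dien-2-yl trifluoromethanesulfonate | C=C(OS(=O)(=O)C(F)(F)F)CCC=C(C)C | intermediate
3 | (2E)-8-methyl-4-methylidenenona-2,7-dienal | O=C/C=C/C(=C)CCC=C(C)C | intermediate
4 | (S)-(+)-carvone | O=C1C[C@@H](C(C)=C)CC=C1C | starting material
5 | tert-butyl(3-iodopropoxy)dimethylsilane | ICCCO[Si](C)(C)C(C)(C)C | starting material
6 | 6-[3-(tert-butyldimethylsilyloxy)propyl]carvone; chain at C-6 trans to isopropenyl at C-5 | O=C1[C@H](CCCO[Si](C)(C)C(C)(C)C)[C@@H](C(C)=C)CC=C1C | intermediate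
7 | epoxy ketone: enone C=C of 6 epoxidised; epoxide oxygen trans to isopropenyl and cis to the chain | O=C1[C@H](CCCO[Si](C)(C)C(C)(C)C)[C@@H](C(C)=C)C[C@@H]2O[C@]12C | intermediate
8 | α-methoxy hydroperoxide: isopropenyl of 7 converted into C(CH3)(OCH3)OOH | O=C1[C@H](CCCO[Si](C)(C)C(C)(C)C)[C@@H](C(C)(OC)OO)C[C@@H]2O[C@]12C | intermediate
9 | acetoxy epoxy ketone: isopropenyl of 7 replaced by acetoxy on the same face (trans to the chain and to the epoxide oxygen) | O=C1[C@H](CCCO[Si](C)(C)C(C)(C)C)[C@@H](OC(C)=O)C[C@@H]2O[C@]12C | intermediate
10 | tertiary 1-ethoxyvinyl carbinol from 9 (ethoxyvinyl drawn on the face of the ring methyl; this centre is ionized later) | C=C(OCC)[C@@]1(O)[C@H](CCCO[Si](C)(C)C(C)(C)C)[C@@H](OC(C)=O)C[C@@H]2O[C@]12C | intermediate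
11 | triol: ring A with C(OH)(1-ethoxyvinyl), C(CH3)(OH) cis to the chain, CH(OH) trans to the chain, CH(silyloxypropyl) | C=C(OCC)[C@@]1(O)[C@H](CCCO[Si](C)(C)C(C)(C)C)[C@@H](O)CC[C@]1(C)O | intermediate
12 | vinyl ether of the secondary hydroxyl of 11 | C=C(OCC)[C@@]1(O)[C@H](CCCO[Si](C)(C)C(C)(C)C)[C@@H](OC=C)CC[C@]1(C)O | intermediate
13 | bis(trimethylsilyl) ether of 12 (both tertiary hydroxyls silylated) | C=C(OCC)[C@@]1(O[Si](C)(C)C)[C@H](CCCO[Si](C)(C)C(C)(C)C)[C@@H](OC=C)CC[C@]1(C)O[Si](C)(C)C | intermediate
14 | oxa-bridged cycloadduct: spiro[4.5]decane with 1-ethoxy-1-ene in ring B, oxygen bridge from C-3 (ring B) to C-9 (ring A), 6-OSiMe3 | CCOC1=C[C@H]2C[C@]13[C@H](CCCO[Si](C)(C)C(C)(C)C)[C@@H](O2)CC[C@]3(C)O[Si](C)(C)C | intermediate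
15 | spiro enone diol: 6,9-dihydroxy-6-methyl-10-[3-(tert-butyldimethylsilyloxy)propyl]spiro[4.5]dec-2-en-1-one; C-1, 6-OH and the 10-chain on one face of ring A; 6-CH3, C-4 and 9-OH on the other | O=C1C=CC[C@]12[C@H](CCCO[Si](C)(C)C(C)(C)C)[C@@H](O)CC[C@]2(C)O | intermediate
16 | p-toluenesulfonylhydrazone of 15 | Cc1ccc(cc1)S(=O)(=O)NN=C1C=CC[C@]12[C@H](CCCO[Si](C)(C)C(C)(C)C)[C@@H](O)CC[C@]2(C)O | intermediate
17 | spiro[4.5]dec-1-ene-6,9-diol with the substituents and configurations of 15 | C1=C[C@]2(CC1)[C@H](CCCO[Si](C)(C)C(C)(C)C)[C@@H](O)CC[C@]2(C)O | intermediate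
18 | 9-ketone of 17 | C1=C[C@]2(CC1)[C@H](CCCO[Si](C)(C)C(C)(C)C)C(=O)CC[C@]2(C)O | intermediate
19 | 9-hydroxy-9-isopropenyl compound from 18 (carbinol configuration of no consequence) | C1=C[C@]2(CC1)[C@H](CCCO[Si](C)(C)C(C)(C)C)[C@@](O)(C(C)=C)CC[C@]2(C)O | intermediate
20 | ring-A enal: 2-(spiro[4.5]dec-1-en-9-ylidene)propanal with CHO syn to C-10 | C1=C[C@]2(CC1)[C@H](CCCO[Si](C)(C)C(C)(C)C)/C(=C(/C)C=O)CC[C@]2(C)O | intermediate
21 | ring-A allylic alcohol from 20 | C1=C[C@]2(CC1)[C@H](CCCO[Si](C)(C)C(C)(C)C)/C(=C(/C)CO)CC[C@]2(C)O | intermediate
22 | bis(tert-butyldimethylsilyl) ether from 21 | C1=C[C@]2(CC1)[C@H](CCCO[Si](C)(C)C(C)(C)C)/C(=C(/C)CO[Si](C)(C)C(C)(C)C)CC[C@]2(C)O | intermediate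
23 | 1,2-epoxide of 22; epoxide oxygen on the face of the tertiary hydroxyl | O1[C@H]2CC[C@]3([C@H](CCCO[Si](C)(C)C(C)(C)C)/C(=C(/C)CO[Si](C)(C)C(C)(C)C)CC[C@]3(C)O)[C@@H]12 | intermediate
24 | hydroxy nitrile: 2-(cyanomethyl) trans to 1-OH; 1-OH cis to C-6 | N#CC[C@@H]1CC[C@]2([C@H](CCCO[Si](C)(C)C(C)(C)C)/C(=C(/C)CO[Si](C)(C)C(C)(C)C)CC[C@]2(C)O)[C@H]1O | intermediate
25 | hydroxy aldehyde from 24 | O=CC[C@@H]1CC[C@]2([C@H](CCCO[Si](C)(C)C(C)(C)C)/C(=C(/C)CO[Si](C)(C)C(C)(C)C)CC[C@]2(C)O)[C@H]1O | intermediate
26 | 2-substituted (2E,4E)-trienal | C=C(/C=C/C=C(/C=O)[C@@H]1CC[C@]2([C@H](CCCO[Si](C)(C)C(C)(C)C)/C(=C(/C)CO[Si](C)(C)C(C)(C)C)CC[C@]2(C)O)[C@H]1O)CCC=C(C)C | intermediate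
27 | primary allylic alcohol from 26 | C=C(/C=C/C=C(/CO)[C@@H]1CC[C@]2([C@H](CCCO[Si](C)(C)C(C)(C)C)/C(=C(/C)CO[Si](C)(C)C(C)(C)C)CC[C@]2(C)O)[C@H]1O)CCC=C(C)C | intermediate
28 | allylic acetate of 27 | C=C(/C=C/C=C(/COC(C)=O)[C@@H]1CC[C@]2([C@H](CCCO[Si](C)(C)C(C)(C)C)/C(=C(/C)CO[Si](C)(C)C(C)(C)C)CC[C@]2(C)O)[C@H]1O)CCC=C(C)C | intermediate
29 | desilylated triol acetate (the target with CH2OH in place of CHO) | C=C(/C=C/C=C(/COC(C)=O)[C@@H]1CC[C@]2([C@H](CCCO)/C(=C(/C)CO)CC[C@]2(C)O)[C@H]1O)CCC=C(C)C | intermediate
30 | CNP0204268.2 | C=C(/C=C/C=C(/COC(C)=O)[C@@H]1CC[C@]2([C@H](CCCO)/C(=C(/C)C=O)CC[C@]2(C)O)[C@H]1O)CCC=C(C)C | target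

**Count and risks**
Total steps: 23. Longest linear sequence: 21 (steps 3 to 23); steps 1 and 2 make dienal 3 for the convergent step 19.

Step 9 (proposed new method). The risk is in the second ring closure: the oxa-bridged adduct is strained (ring A must leave its chair), so the cyclic oxocarbenium ion formed after the first C–C bond may be lost by proton loss or hydration before the cyclopentane closes. The fallback separates the two bonds with known chemistry and sets out from 12. The same ionization (Me3SiOTf, hindered pyridine, CH2Cl2, −78 °C; a cation–olefin cyclization ended by the tethered enol ether, which still fixes the spiro centre) is quenched cold with aqueous NaHCO3 and then dilute acid, to collect the monocyclised product as the bicyclic keto lactol F1. Intramolecular aldol condensation of this masked 1,4-keto aldehyde (pyrrolidine, acetic acid, THF/MeOH, 23 °C) would then close the cyclopentenone and release the secondary hydroxyl, and the route is rejoined at 15.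

Step 13. The [3,3] shift of the hindered tertiary chromate ester to a tetrasubstituted alkene may be slow and may be overtaken by over-oxidation, and the isomer ratio may be poor. The fallback sets out from ketone 18: Peterson olefination with the lithium derivative of N-tert-butyl-2-(triethylsilyl)propan-1-imine (THF, −78 to 0 °C) would give the unsaturated N-tert-butyl aldimine F2, and hydrolysis with aqueous oxalic acid, which also equilibrates the double bond, comes back to the route at enal 20.

Step 19. Self-condensation of the enolizable aldehyde and oligomerisation of the dienal may compete under amine catalysis. The fallback is a directed aldol condensation through a metalated imine (Wittig directed aldol) and sets out from 25: condensation with cyclohexylamine (MgSO4, CH2Cl2) would give the N-cyclohexyl aldimine F3; LiN(i-Pr)2 (excess, THF, −78 °C) and then dienal 3 would give the β-hydroxy imine F4; aqueous oxalic acid would hydrolyse and dehydrate it, and the route is rejoined at trienal 26.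

**Further compounds**
F1 | step 9 | bicyclic keto lactol: 2-oxabicyclo[3.3.1]nonane hemiacetal with acetyl on the bridgehead that becomes the spiro carbon | CC(=O)[C@@]12CC(O)O[C@@H](CC[C@]1(C)O)[C@H]2CCCO[Si](C)(C)C(C)(C)C
F2 | step 13 | N-tert-butyl aldimine of enal 20 (C=C geometry not fixed) | C1=C[C@]2(CC1)[C@H](CCCO[Si](C)(C)C(C)(C)C)C(=C(C)C=NC(C)(C)C)CC[C@]2(C)O
F3 | step 19 | N-cyclohexyl aldimine of 25 | C1CCC(CC1)N=CC[C@@H]2CC[C@]3([C@H](CCCO[Si](C)(C)C(C)(C)C)/C(=C(/C)CO[Si](C)(C)C(C)(C)C)CC[C@]3(C)O)[C@H]2O
F4 | step 19 | β-hydroxy imine from F3 and 3 (two new centres not fixed) | C1CCC(CC1)N=CC(C(O)/C=C/C(=C)CCC=C(C)C)[C@@H]2CC[C@]3([C@H](CCCO[Si](C)(C)C(C)(C)C)/C(=C(/C)CO[Si](C)(C)C(C)(C)C)CC[C@]3(C)O)[C@H]2O
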